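**Strategy.** The route rests on opening the cyclopentane ring B (C5, C6, C8, C9, C10) at its two fusion bonds: C5–C10, shared with ring A, and C8–C9, shared with ring C. One radical chain closes both. A C5 radical adds to C10 of a (Z)-enal and closes ring A; the C9 α-formyl radical so formed adds to C8 of a cyclopentenyl enol pivalate, closing ring B and spiro-attaching ring D. This formal (3+2) annulation sets C5, C8, C9 and C10, two of them quaternary. The precursor is an acyclic C3–C11 chain that carries a C5 thionocarbonate, the C6 ester and the ring D enol ester.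

Key step: step 14

Remark: carbon labels (C1–C20, rings A–D) follow gibberellane numbering of the target, and α/β refer to the usual drawing with H-5 and H-9 β; 1,4-dioxaspiro[4.4]nonan-7-one is taken as a purchasable building block.

Step 1
Reactants: 1 nerol
Product: 2 neryl 4-methoxybenzyl ether
Conditions: NaH, 4-methoxybenzyl chloride, n-Bu4NI (cat.), THF/DMF, 0 °C to rt
Reagents that add atoms: 4-methoxybenzyl chloride, COc1ccc(CCl)cc1
Why: Williamson etherification of the primary allylic alkoxide protects the future C11 oxygen and leaves the Z alkene untouched.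

Step 2
Reactants: 2 neryl 4-methoxybenzyl ether
Product: 4 (4Z)-6-[(4-methoxybenzyl)oxy]-4-methylhex-4-enal, via epoxide 3 (not isolated)
Conditions: mCPBA (1.0 equiv), CH2Cl2, −20 °C; then H5IO6, THF/H2O, 0 °C
Reagents that add atoms: mCPBA, O=C(OO)c1cccc(Cl)c1
Why: Epoxidation should prefer the electron-richer distal trisubstituted alkene over the one deactivated by the allylic ether, and periodic acid cleavage of the epoxide gives the C3 aldehyde.

Step 3
Reactants: 4 (4Z)-6-[(4-methoxybenzyl)oxy]-4-methylhex-4-enal; 5 (4R)-4-benzyl-3-propanoyl-1,3-oxazolidin-2-one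
Product: 8 (4R)-4-benzyl-3-[(2R,3S,6Z)-3-hydroxy-8-[(4-methoxybenzyl)oxy]-2,6-dimethyloct-6-enoyl]-1,3-oxazolidin-2-one, via boron enolate 6 (not isolated), via boron aldolate 7 (not isolated)
Conditions: Bu2BOTf, i-Pr2NEt, CH2Cl2, −78 to 0 °C; then 4, −78 °C; pH 7 buffer, MeOH, H2O2, 0 °C
Reagents that add atoms: none
Why: Evans syn aldol reaction through the (Z)-boron enolate and a Zimmerman–Traxler chair, in which the (R)-auxiliary sets the C3 carbinol as S.

Step 4
Reactants: 8 Evans aldol adduct
Product: 9 methyl (2R,3S,6Z)-3-hydroxy-8-[(4-methoxybenzyl)oxy]-2,6-dimethyloct-6-enoate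
Conditions: NaOMe (cat.), MeOH, 0 °C
Reagents that add atoms: methanol, CO
Why: Methoxide attacks the exocyclic imide carbonyl selectively, so transesterification releases the auxiliary without retro-aldol at 0 °C.

Step 5
Reactants: 9 methyl (2R,3S,6Z)-3-hydroxy-8-[(4-methoxybenzyl)oxy]-2,6-dimethyloct-6-enoate
Product: 11 methyl (2S,3S,6Z)-3-hydroxy-2-(hydroxymethyl)-8-[(4-methoxybenzyl)oxy]-2,6-dimethyloct-6-enoate, via dilithium dianion 10 (not isolated)
Conditions: LiN(i-Pr)2 (2.3 equiv), THF, −78 to −20 °C; then CH2O (gas), −78 °C; aq. NH4Cl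
Reagents that add atoms: formaldehyde, C=O
Why: Fráter–Seebach reaction of the lithium-chelated β-alkoxide enolate, in which formaldehyde enters anti to the C2 side chain and creates the quaternary C4 with the C18/C19 arrangement of the target.

Step 6
Reactants: 11 diol ester
Product: 12 methyl (2R,3S,6Z)-2-formyl-3-hydroxy-8-[(4-methoxybenzyl)oxy]-2,6-dimethyloct-6-enoate
Conditions: TEMPO (cat.), PhI(OAc)2, CH2Cl2, rt
Reagents that add atoms: none
Why: Oxoammonium oxidation is selective for the primary alcohol, and the resulting aldehyde (C5) cannot enolize because C4 is quaternary.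

Step 7
Reactants: 12 hydroxy aldehyde
Product: 13 methyl (2R,3S,6Z)-2-formyl-8-[(4-methoxybenzyl)oxy]-2,6-dimethyl-3-[(triethylsilyl)oxy]oct-6-enoate
Conditions: Et3SiOTf, 2,6-lutidine, CH2Cl2, −78 °C
Reagents that add atoms: triethylsilyl triflate, CC[Si](CC)(CC)OS(=O)(=O)C(F)(F)F
Why: Silylation of the hindered C3 alcohol blocks retro-aldol cleavage in the basic coupling step and is removed later by dilute acid.

Step 8
Reactants: 14 1,4-dioxaspiro[4.4]nonan-7-one; 15 methyl bromoacetate
Product: 17 methyl 2-(7-oxo-1,4-dioxaspiro[4.4]nonan-8-yl)acetate, via lithium enolate 16 (not isolated)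
Conditions: LiN(i-Pr)2, THF, −78 °C; then 15, −78 to −20 °C
Reagents that add atoms: none
Why: Kinetic deprotonation should occur at the α-methylene remote from the dioxolane, and the enolate is alkylated there to attach the future C6–C7 unit to C8.

Step 9
Reactants: 17 methyl 2-(7-oxo-1,4-dioxaspiro[4.4]nonan-8-yl)acetate
Product: 18 methyl 2-{7-[(trimethylsilyl)oxy]-1,4-dioxaspiro[4.4]non-7-en-8-yl}acetate
Conditions: Me3SiCl, NaI, Et3N, MeCN, rt
Reagents that add atoms: chlorotrimethylsilane, C[Si](C)(C)Cl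
Why: Equilibrating silylation with iodotrimethylsilane formed in the flask gives the thermodynamic, tetrasubstituted silyl enol ether on the C8 side, away from the ketal.

Step 10
Reactants: 18 silyl enol ether
Product: 20 methyl 2-[7-(pivaloyloxy)-1,4-dioxaspiro[4.4]non-7-en-8-yl]acetate, via potassium enolate 19 (not isolated)
Conditions: KOt-Bu, THF, −78 to −40 °C; then t-BuCOCl, −78 °C
Reagents that add atoms: pivaloyl chloride, CC(C)(C)C(=O)Cl
Why: Alkoxide cleavage of the Si–O bond releases the enolate regiospecifically, and the hard, hindered acyl chloride acylates it on oxygen to give the C8=C14 enol pivalate.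

Step 11
Reactants: 20 ring D enol pivalate ester; 13 aldehyde
Product: 23 acyclic C5 phenyl thionocarbonate (3S,4S,5R,6R) of the coupled C3–C11 chain, via lithium dienolate 21 (not isolated), via lithium aldolate 22 (not isolated)
Conditions: LiN(i-Pr)2, THF/DMPU (4:1), −78 °C; then 13, −78 °C; then PhOC(=S)Cl, −78 to −40 °C
Reagents that add atoms: O-phenyl chlorothionoformate, S=C(Cl)Oc1ccccc1
Why: Aldol addition of the Z(O)-lithium enolate (syn through a Zimmerman–Traxler chair) to the face of the neopentyl aldehyde anti to its C3 branch (Felkin–Anh and ester-chelate models agree) should give the 6R configuration, and the aldolate is trapped at low temperature as the radical precursor before retro-aldol or elimination can occur.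

Step 12
Reactants: 23 acyclic thionocarbonate
Product: 24 (Z)-allylic alcohol (C11 OH) of the same chain
Conditions: DDQ, CH2Cl2/pH 7 buffer (10:1), 0 °C to rt
Reagents that add atoms: none
Why: Oxidative cleavage of the 4-methoxybenzyl ether under neutral buffered conditions should spare the enol ester, ketal, silyl ether and thionocarbonate.

Step 13
Reactants: 24 (Z)-allylic alcohol
Product: 25 (Z)-enal (C11 aldehyde), cascade precursor
Conditions: MnO2, CH2Cl2, rt, dark
Reagents that add atoms: none
Why: MnO2 oxidizes only the allylic alcohol and should keep the Z geometry, which places the formyl group cis to C1.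

Step 14
Reactants: 25 (Z)-enal thionocarbonate
Product: 26 tricyclic aldehyde: rings A and B trans-fused (H-5β, 10α-methyl), 9α-formyl, 6β-CO2Me, 4α-CO2Me, 3β-OSiEt3, C8 spiro to ring D with C14 (OPiv) on the α face and the C16 ketal
Conditions: Bu3SnH (1.3 equiv, syringe pump, 8 h), AIBN (cat.), benzene, 80 °C, 2 mM
Reagents that add atoms: none
Why: Bu3Sn• adds to the thiocarbonyl sulfur and the C5–O bond fragments (Barton–McCombie mode) to a secondary C5 radical; this nucleophilic radical adds to C10, the β-carbon of the (Z)-enal, and the electrophilic C9 α-formyl radical then adds to C8, the oxygen-free carbon of the enol pivalate, before the C14 α-acyloxy radical takes hydrogen from Bu3SnH. The closest known reaction type is the tin hydride tandem radical cyclization used as a (3+2) radical annulation of a homoallyl-type radical across an alkene. Ring A closes 6-exo-trig and ring B 5-exo-trig; 6-endo attack at the oxygen-bearing C14 is polarity-mismatched. C5 and C10 are set in a chair transition state with C6 equatorial, the C4 ester axial and the formyl group of the Z-enal over the axial H-5, which puts C20 axial and C9 equatorial (trans A/B fusion); C8 is set by allylic 1,3-strain, which turns the pivaloyloxy-bearing C14 to the face of H-6; C9 is set by the chair-like 5-exo transition state with the formyl group pseudo-equatorial and cis to C14. The step needs chemoselectivity (the thionocarbonate must react with Bu3Sn• faster than the enal), polarity-matched regioselectivity, and two cyclizations that outrun hydrogen transfer, which slow addition of Bu3SnH at high dilution is meant to secure.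

Step 15
Reactants: 26 tricyclic aldehyde
Product: 27 methyl enol ether (C11=C12–OMe, E/Z mixture)
Conditions: Ph3P(CH2OMe)Cl, KN(SiMe3)2, THF, 0 °C; then 26, −78 to 0 °C
Reagents that add atoms: (methoxymethyl)triphenylphosphonium chloride, COC[P+](c1ccccc1)(c1ccccc1)c1ccccc1.[Cl-]
Why: Wittig methoxymethylenation of the hindered but reactive aldehyde adds C12 at the aldehyde oxidation level, and C9 is no longer epimerizable afterwards.

Step 16
Reactants: 27 methyl enol ether
Product: 29 enone aldehyde (C12 aldehyde; C13=C14–C16=O cyclopentenone; free 3β-OH), via keto aldehyde 28 (not isolated)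
Conditions: 1 M HCl, THF, rt; then DBU, CH2Cl2, 0 °C to rt
Reagents that add atoms: water, O
Why: Dilute acid hydrolyzes the enol ether, the dioxolane and the triethylsilyl ether, and DBU then eliminates pivalate from the β-acyloxy ketone (E1cB), so the temporary C14 oxygen becomes the C13=C14 enone.

Step 17
Reactants: 29 enone aldehyde
Product: 30 17-nor-16-ketone dimethyl ester with the 3β,12β-diol (rings C and D closed, full gibberellane ring system)
Conditions: [(Ph3P)CuH]6, toluene, −40 to 0 °C; aq. NH4Cl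
Reagents that add atoms: none
Why: Reductive aldol cyclization: conjugate hydride delivery to C14 gives the copper enolate regiospecifically at C13, which adds to the C12 aldehyde on the α-face arm to close the six-membered ring C of the bicyclo[3.2.1]octane; the chelated chair should place the 12-OH syn to C16, and this centre is corrected in steps 19 and 20.

Step 18
Reactants: 30 hydroxy ketone
Product: 31 12-epimer of the target dimethyl ester (3β,12β-diol with the 16-methylene group)
Conditions: Zn, CH2Br2, TiCl4, THF/CH2Cl2, 0 °C to rt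
Reagents that add atoms: dibromomethane, BrCBr
Why: The non-basic Zn/CH2Br2/TiCl4 methylenation converts the C16 ketone into the exocyclic alkene without retro-aldol of the β-hydroxy ketone.

Step 19
Reactants: 31 diol
Product: 32 3,12-diketone dimethyl ester with the 16-methylene group
Conditions: Dess–Martin periodinane, NaHCO3, CH2Cl2, rt
Reagents that add atoms: none
Why: Both secondary alcohols are oxidized, and the 12-ketone cannot conjugate with the 16-alkene because C13 is a bridgehead.

Step 20
Reactants: 32 diketone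
Product: 33 dimethyl ester of the target (3β,12α-diol)
Conditions: LiBH(s-Bu)3, THF, −78 °C; aq. NH4Cl
Reagents that add atoms: none
Why: The bulky hydride should attack both ketones along the equatorial trajectory (the axial face of C12 is blocked by C10, that of C3 by the ring A axial hydrogens), giving the axial 3β- and 12α-alcohols, and the hindered esters should survive at −78 °C.

Step 21
Reactants: 33 dimethyl ester of the target
Product: 34 target gibberellin (3β,12α-dihydroxy-16-ene-7,19-dioic acid of the C20 gibberellane skeleton)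
Conditions: NaSEt, DMF, 100 °C; then aq. HCl
Reagents that add atoms: none
Why: SN2 demethylation by thiolate at the methyl carbons cleaves both hindered esters (C7 and the neopentyl C19) without epimerization or alkene migration.

**Compound list**

1 | nerol, (2Z)-3,7-dimethylocta-2,6-dien-1-ol | CC(C)=CCC/C(C)=C\CO | starting material
2 | neryl 4-methoxybenzyl ether | CC(C)=CCC/C(C)=C\COCc1ccc(OC)cc1 | intermediate
3 | 6,7-epoxide of 2 (both epoxide configurations) | CC1(C)OC1CC/C(C)=C\COCc1ccc(OC)cc1 | intermediate (not isolated)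
4 | (4Z)-6-[(4-methoxybenzyl)oxy]-4-methylhex-4-enal | O=CCC/C(C)=C\COCc1ccc(OC)cc1 | intermediate
5 | (4R)-4-benzyl-3-propanoyl-1,3-oxazolidin-2-one | CCC(=O)N1C(=O)OC[C@H]1Cc1ccccc1 | starting material
6 | (Z)-dibutylboron enolate of 5 | C/C=C(\OB(CCCC)CCCC)N1C(=O)OC[C@H]1Cc1ccccc1 | intermediate (not isolated)
7 | dibutylboron aldolate of 8 | C[C@@H](C(=O)N1C(=O)OC[C@H]1Cc1ccccc1)[C@@H](OB(CCCC)CCCC)CC/C(C)=C\COCc1ccc(OC)cc1 | intermediate (not isolated)
8 | (4R)-4-benzyl-3-[(2R,3S,6Z)-3-hydroxy-8-[(4-methoxybenzyl)oxy]-2,6-dimethyloct-6-enoyl]-1,3-oxazolidin-2-one | C[C@@H](C(=O)N1C(=O)OC[C@H]1Cc1ccccc1)[C@@H](O)CC/C(C)=C\COCc1ccc(OC)cc1 | intermediate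
9 | methyl (2R,3S,6Z)-3-hydroxy-8-[(4-methoxybenzyl)oxy]-2,6-dimethyloct-6-enoate | COC(=O)[C@H](C)[C@@H](O)CC/C(C)=C\COCc1ccc(OC)cc1 | intermediate
10 | dilithium alkoxide enolate of 9 | [Li+].[Li+].COC([O-])=C(C)[C@@H]([O-])CC/C(C)=C\COCc1ccc(OC)cc1 | intermediate (not isolated)
11 | methyl (2S,3S,6Z)-3-hydroxy-2-(hydroxymethyl)-8-[(4-methoxybenzyl)oxy]-2,6-dimethyloct-6-enoate | COC(=O)[C@@](C)(CO)[C@@H](O)CC/C(C)=C\COCc1ccc(OC)cc1 | intermediate
12 | methyl (2R,3S,6Z)-2-formyl-3-hydroxy-8-[(4-methoxybenzyl)oxy]-2,6-dimethyloct-6-enoate | COC(=O)[C@@](C)(C=O)[C@@H](O)CC/C(C)=C\COCc1ccc(OC)cc1 | intermediate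
13 | methyl (2R,3S,6Z)-2-formyl-8-[(4-methoxybenzyl)oxy]-2,6-dimethyl-3-[(triethylsilyl)oxy]oct-6-enoate | COC(=O)[C@@](C)(C=O)[C@@H](O[Si](CC)(CC)CC)CC/C(C)=C\COCc1ccc(OC)cc1 | intermediate
14 | 1,4-dioxaspiro[4.4]nonan-7-one | O=C1CCC2(C1)OCCO2 | starting material
15 | methyl bromoacetate | COC(=O)CBr | starting material
16 | lithium 1,4-dioxaspiro[4.4]non-7-en-7-olate | [Li+].[O-]C1=CCC2(C1)OCCO2 | intermediate (not isolated)
17 | methyl 2-(7-oxo-1,4-dioxaspiro[4.4]nonan-8-yl)acetate (racemic) | COC(=O)CC1CC2(CC1=O)OCCO2 | intermediate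
18 | methyl 2-{7-[(trimethylsilyl)oxy]-1,4-dioxaspiro[4.4]non-7-en-8-yl}acetate | COC(=O)CC1=C(O[Si](C)(C)C)CC2(C1)OCCO2 | intermediate
19 | potassium enolate from 18 | [K+].COC(=O)CC1=C([O-])CC2(C1)OCCO2 | intermediate (not isolated)
20 | methyl 2-[7-(pivaloyloxy)-1,4-dioxaspiro[4.4]non-7-en-8-yl]acetate | COC(=O)CC1=C(OC(=O)C(C)(C)C)CC2(C1)OCCO2 | intermediate
21 | Z(O)-lithium dienolate of 20 | [Li+].[O-]/C(OC)=C\C1=C(OC(=O)C(C)(C)C)CC2(C1)OCCO2 | intermediate (not isolated)
22 | lithium aldolate (C5 alkoxide) of the coupled chain | [Li+].COC(=O)[C@H](C1=C(OC(=O)C(C)(C)C)CC2(C1)OCCO2)[C@@H]([O-])[C@](C)(C(=O)OC)[C@@H](O[Si](CC)(CC)CC)CC/C(C)=C\COCc1ccc(OC)cc1 | intermediate (not isolated)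
23 | acyclic thionocarbonate (3S,4S,5R,6R): C19 and C7 methyl esters, C3 OSiEt3, C5 OC(=S)OPh, C6 bearing the 7-(pivaloyloxy)-1,4-dioxaspiro[4.4]non-7-en-8-yl ring, (Z)-C9=C10, C11 O-(4-methoxybenzyl) | COC(=O)[C@H](C1=C(OC(=O)C(C)(C)C)CC2(C1)OCCO2)[C@@H](OC(=S)Oc1ccccc1)[C@](C)(C(=O)OC)[C@@H](O[Si](CC)(CC)CC)CC/C(C)=C\COCc1ccc(OC)cc1 | intermediate
24 | (Z)-allylic alcohol (C11 OH) thionocarbonate | COC(=O)[C@H](C1=C(OC(=O)C(C)(C)C)CC2(C1)OCCO2)[C@@H](OC(=S)Oc1ccccc1)[C@](C)(C(=O)OC)[C@@H](O[Si](CC)(CC)CC)CC/C(C)=C\CO | intermediate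
25 | (Z)-enal thionocarbonate, cascade precursor | COC(=O)[C@H](C1=C(OC(=O)C(C)(C)C)CC2(C1)OCCO2)[C@@H](OC(=S)Oc1ccccc1)[C@](C)(C(=O)OC)[C@@H](O[Si](CC)(CC)CC)CC/C(C)=C\C=O | intermediate
26 | tricyclic aldehyde (rings A, B, D; 9α-CHO; C14 OPiv, either configuration) | O=C[C@H]1[C@]2(C)CC[C@H](O[Si](CC)(CC)CC)[C@@](C)(C(=O)OC)[C@H]2[C@H](C(=O)OC)[C@]13CC4(OCCO4)CC3OC(=O)C(C)(C)C | intermediate
27 | methyl enol ether of the homologated aldehyde (E/Z) | COC=C[C@H]1[C@]2(C)CC[C@H](O[Si](CC)(CC)CC)[C@@](C)(C(=O)OC)[C@H]2[C@H](C(=O)OC)[C@]13CC4(OCCO4)CC3OC(=O)C(C)(C)C | intermediate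
28 | keto aldehyde with C14 pivalate and free 3β-OH | O=CC[C@H]1[C@]2(C)CC[C@H](O)[C@@](C)(C(=O)OC)[C@H]2[C@H](C(=O)OC)[C@]13CC(=O)CC3OC(=O)C(C)(C)C | intermediate (not isolated)
29 | enone aldehyde (C13=C14–C16=O, C12 aldehyde) | O=CC[C@H]1[C@]2(C)CC[C@H](O)[C@@](C)(C(=O)OC)[C@H]2[C@H](C(=O)OC)[C@]13CC(=O)C=C3 | intermediate
30 | 17-nor-16-ketone dimethyl ester with 3β,12β-diol (tetracyclic gibberellane ring system) | O=C1C[C@]23C[C@H]1[C@H](O)C[C@H]2[C@]1(C)CC[C@H](O)[C@@](C)(C(=O)OC)[C@H]1[C@@H]3C(=O)OC | intermediate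
31 | 12-epimer of the target dimethyl ester (3β,12β-diol, 16-methylene) | C=C1C[C@]23C[C@H]1[C@H](O)C[C@H]2[C@]1(C)CC[C@H](O)[C@@](C)(C(=O)OC)[C@H]1[C@@H]3C(=O)OC | intermediate
32 | 3,12-diketone dimethyl ester with 16-methylene | C=C1C[C@]23C[C@H]1C(=O)C[C@H]2[C@]1(C)CCC(=O)[C@@](C)(C(=O)OC)[C@H]1[C@@H]3C(=O)OC | intermediate
33 | dimethyl ester of the target (3β,12α-diol, 16-methylene) | C=C1C[C@]23C[C@H]1[C@@H](O)C[C@H]2[C@]1(C)CC[C@H](O)[C@@](C)(C(=O)OC)[C@H]1[C@@H]3C(=O)OC | intermediate
34 | target gibberellin (3β,12α-dihydroxy-16-ene-7,19-dioic acid of the C20 gibberellane skeleton) | C=C1C[C@]23C[C@H]1[C@@H](O)C[C@H]2[C@]1(C)CC[C@H](O)[C@@](C)(C(=O)O)[C@H]1[C@@H]3C(=O)O | target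

**Step count.** 21 steps in total; the longest linear sequence is 18 steps (steps 1–7 and 11–21).

**Steps most likely to fail**

1. Step 14. Hydrogen transfer to the C9 radical may outrun the second ring closure, or the facial selectivity at C10 and C8 may be poor. Fallback, from 25 back to 26: run the first closure alone with Bu3SnH/AIBN at 0.05 M to give the ring A aldehyde F1. Install a radical handle at C9 by enamine-catalysed α-selenenylation (N-(phenylseleno)phthalimide, pyrrolidine cat., CH2Cl2) to give the α-phenylseleno aldehyde F2. Close ring B in a separate 5-exo cyclization (Bu3SnH, AIBN, benzene, 80 °C, high dilution), which regenerates only the C9 radical and returns to 26.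

2. Step 11. The syn selectivity of the lithium aldol may erode (wrong C6), or the pivaloyl group may migrate to the enolate carbon before the aldehyde is added. Fallback, from 20 and 13 back to 23: trap 20 in situ (LiN(i-Pr)2, Me3SiCl, THF/DMPU, −78 °C) as the silyl ketene acetal F3. Run a chelation-controlled Mukaiyama aldol with 13 (MgBr2·OEt2, CH2Cl2, −78 °C) to give the β-hydroxy ester F4. Acylate F4 with PhOC(=S)Cl, pyridine and DMAP to reach 23.

3. Step 17. The copper hydride may reduce the aldehyde 1,2, or the copper enolate may be protonated before it closes the bridged ring. Fallback, from 29 back to 30: hydrogenate the enone (H2, Pd/C, EtOAc) to the saturated keto aldehyde F5. Close ring C by a reversible base aldol (NaOMe, MeOH, rt); only the C13 enolate can reach the C12 aldehyde on the α-face arm, and the bridged product cannot dehydrate.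

**Further compounds**

F1 | step 14 | ring A aldehyde (C9 methylene; ring D enol pivalate intact) | O=CC[C@]1(C)CC[C@H](O[Si](CC)(CC)CC)[C@@](C)(C(=O)OC)[C@H]1[C@H](C(=O)OC)C1=C(OC(=O)C(C)(C)C)CC2(C1)OCCO2
F2 | step 14 | C9 phenylseleno aldehyde (both C9 configurations) | O=CC([Se]c1ccccc1)[C@]2(C)CC[C@H](O[Si](CC)(CC)CC)[C@@](C)(C(=O)OC)[C@H]2[C@H](C(=O)OC)C1=C(OC(=O)C(C)(C)C)CC3(C1)OCCO3
F3 | step 11 | trimethylsilyl ketene acetal of 20 | COC(O[Si](C)(C)C)=CC1=C(OC(=O)C(C)(C)C)CC2(C1)OCCO2
F4 | step 11 | β-hydroxy ester (free C5 alcohol of 23) | COC(=O)[C@H](C1=C(OC(=O)C(C)(C)C)CC2(C1)OCCO2)[C@@H](O)[C@](C)(C(=O)OC)[C@@H](O[Si](CC)(CC)CC)CC/C(C)=C\COCc1ccc(OC)cc1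
F5 | step 17 | saturated keto aldehyde (C16 ketone, C12 aldehyde) | O=CC[C@H]1[C@]2(C)CC[C@H](O)[C@@](C)(C(=O)OC)[C@H]2[C@H](C(=O)OC)[C@]13CC(=O)CC3
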